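**Retrosynthetic overview**

1. Locants follow 3,7-dioxabicyclo[3.3.0]octane (C1 carbinol, C2 and C6 aryl carbons, C5 ring-fusion CH; ring A = C1–C2–O3–C4–C5, ring B = C1–C5–C6–O7–C8). The last step is a cis-hydrogenation of a C5=C6 enol ether from the hydroxyl face, which sets H-5 and H-6 and so places the C6 aryl endo.
2. The 5,6-didehydro bicycle is made in one operation from an acyclic (R)-α-aryl-α-(3-arylprop-2-ynyloxy)-α′-silyloxy ketone: a silyl Lewis acid makes the alkyne attack the ketone (C1–C5, ring A closes first) and the silyl ether oxygen closes on the resulting vinyl cation (O7–C6, ring B second).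
3. Enabling feature: C1 is a tertiary carbinol carrying C8–O7, so C1–C8–O7 is a hidden 1-oxygenated propan-2-one (electrophilic carbon and nucleophilic oxygen in a 1,3-relationship), and C5–C6 with the electron-rich aryl on C6 is a hidden aryl alkyne; C2–O3–C4 of ring A is the tether.
4. The ketone comes from a terminal alkene (dihydroxylation, monosilylation, oxidation). The alkene comes from an iridium-catalysed asymmetric allylic etherification of a 3,4-dimethoxycinnamyl carbonate with 3-(3,4-dimethoxyphenyl)prop-2-yn-1-ol, which sets C2, the centre that controls C1.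

Key step: step 7

Assumption: the target SMILES is read as (1S,2R,5R,6R), with the C2 aryl cis to the hydroxyl (exo) and the C6 aryl on the concave face (endo); all locants in the Why lines refer to the bicyclic numbering above.

**Step 1**
Reactants: 1 4-iodo-1,2-dimethoxybenzene; 2 prop-2-yn-1-ol
Product: 3 3-(3,4-dimethoxyphenyl)prop-2-yn-1-ol
Conditions: PdCl2(PPh3)2 (2 mol%), CuI (4 mol%), Et3N, THF, rt
Reagents that add atoms: none
Why: Sonogashira coupling of an aryl iodide with a terminal alkyne tolerates the free propargylic hydroxyl and forms no stereocentre.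

**Step 2**
Reactants: 4 (2E)-3-(3,4-dimethoxyphenyl)prop-2-en-1-ol
Product: 5 tert-butyl (2E)-3-(3,4-dimethoxyphenyl)prop-2-en-1-yl carbonate
Conditions: di-tert-butyl dicarbonate, 4-(dimethylamino)pyridine (10 mol%), CH2Cl2, 0 °C to rt
Reagents that add atoms: di-tert-butyl dicarbonate, CC(C)(C)OC(=O)OC(=O)OC(C)(C)C
Why: Amine-catalysed O-acylation of the primary allylic alcohol gives the tert-butyl carbonate, the leaving group for iridium-catalysed allylic substitution, and leaves the E-alkene untouched.

**Step 3**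
Reactants: 3 3-(3,4-dimethoxyphenyl)prop-2-yn-1-ol; 5 tert-butyl (2E)-3-(3,4-dimethoxyphenyl)prop-2-en-1-yl carbonate
Product: 6 4-[(1S)-1-{[3-(3,4-dimethoxyphenyl)prop-2-yn-1-yl]oxy}prop-2-en-1-yl]-1,2-dimethoxybenzene
Conditions: 3 (1.2 equiv), n-BuLi, then CuI, THF, 0 °C; [Ir(cod)Cl]2 (2 mol%), O,O′-(1,1′-binaphthalene-2,2′-diyl) N,N-bis(1-phenylethyl)phosphoramidite (one antipode, 4 mol%), THF, rt
Reagents that add atoms: none
Why: Iridium-catalysed enantioselective allylic etherification of a cinnamyl carbonate with the copper alkoxide of a primary alcohol should deliver the alkoxide to the aryl-bearing allyl terminus (branched ether), and the ligand antipode is chosen so that the new centre, the future C2, has the S configuration shown, which becomes R in the later ketone and in the target.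

**Step 4**
Reactants: 6 4-[(1S)-1-{[3-(3,4-dimethoxyphenyl)prop-2-yn-1-yl]oxy}prop-2-en-1-yl]-1,2-dimethoxybenzene
Product: 7 (3R)-3-(3,4-dimethoxyphenyl)-3-{[3-(3,4-dimethoxyphenyl)prop-2-yn-1-yl]oxy}propane-1,2-diol (both C2 epimers)
Conditions: OsO4 (2 mol%), N-methylmorpholine N-oxide, acetone/H2O 4:1, rt
Reagents that add atoms: N-methylmorpholine N-oxide, C[N+]1([O-])CCOCC1; water, O
Why: Upjohn dihydroxylation should take the terminal alkene much faster than the internal aryl alkyne, and the configuration of the new secondary carbinol does not matter because it is oxidised in step 6.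

**Step 5**
Reactants: 7 (3R)-3-(3,4-dimethoxyphenyl)-3-{[3-(3,4-dimethoxyphenyl)prop-2-yn-1-yl]oxy}propane-1,2-diol
Product: 8 (1R)-1-(3,4-dimethoxyphenyl)-1-{[3-(3,4-dimethoxyphenyl)prop-2-yn-1-yl]oxy}-3-[(triethylsilyl)oxy]propan-2-ol (both C2 epimers)
Conditions: Et3SiCl (1.05 equiv), imidazole, CH2Cl2, −40 °C
Reagents that add atoms: chlorotriethylsilane, CC[Si](Cl)(CC)CC
Why: Selective silylation of the primary hydroxyl of a 1,2-diol at low temperature installs the triethylsilyl group that later serves as the migrating group of the key step.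

**Step 6**
Reactants: 8 (1R)-1-(3,4-dimethoxyphenyl)-1-{[3-(3,4-dimethoxyphenyl)prop-2-yn-1-yl]oxy}-3-[(triethylsilyl)oxy]propan-2-ol
Product: 9 (1R)-1-(3,4-dimethoxyphenyl)-1-{[3-(3,4-dimethoxyphenyl)prop-2-yn-1-yl]oxy}-3-[(triethylsilyl)oxy]propan-2-one
Conditions: Dess–Martin periodinane, NaHCO3, CH2Cl2, 0 °C to rt
Reagents that add atoms: none
Why: Dess–Martin oxidation of the secondary alcohol under buffered, non-basic conditions should give the α-alkoxy-α-aryl ketone without enolisation of the benzylic stereocentre, and the ketone is used at once.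

**Step 7**
Reactants: 9 (1R)-1-(3,4-dimethoxyphenyl)-1-{[3-(3,4-dimethoxyphenyl)prop-2-yn-1-yl]oxy}-3-[(triethylsilyl)oxy]propan-2-one
Product: 11 (1S,2R)-2,6-bis(3,4-dimethoxyphenyl)-3,7-dioxabicyclo[3.3.0]oct-5-en-1-ol (5,6-didehydrogmelinol), via bicyclic triethylsilyl ether 10 (not isolated)
Conditions: Et3SiN(SO2CF3)2 (10 mol%), 2,6-di-tert-butyl-4-methylpyridine (5 mol%), CH2Cl2, −78 to −30 °C; then Bu4NF, THF, 0 °C
Reagents that add atoms: none
Why: Proposed new method: the silyl Lewis acid should convert the ketone into a silyloxocarbenium ion, which the alkyne attacks with the carbon next to its CH2O group (C1–C5 bond; ring A closes 5-exo-dig on the alkyne and exo on the carbonyl) to leave a linear vinyl cation at C6 stabilised by the 3,4-dimethoxyphenyl group, and the oxygen of the CH2OSiEt3 arm then adds to that cation (O7–C6 bond; ring B closes by 5-endo capture of the sp centre) and passes its silyl group to the next ketone, so that the net change is a silyl-catalysed isomerisation. The closest known reaction types are the alkyne Prins cyclisation with capture of the vinyl cation by a nucleophile and the Lewis-acid alkyne–carbonyl metathesis of O-propargyl α-hydroxy ketones, whose first bond-forming event is the same. The one new stereocentre, C1, is controlled by C2: in the ring A transition state the C2 aryl should sit pseudo-equatorial and anti to the CH2OSi arm, which puts the C1 oxygen cis to that aryl as in the target. The step needs the vinyl cation to be taken by the silyl ether oxygen and not by the carbonyl oxygen (oxetene, then metathesis to an enone) or by the C2 aryl ring; the silyl group already on the carbonyl oxygen and the five-membered size of ring B are expected to secure this. Regioselectivity of the alkyne attack is secured by the aryl group, since only attack through the CH2-bearing carbon gives a stabilised cation and a five-membered ring. Bu4NF then frees the tertiary alcohol without acid, which the hydroxy enol ether would not tolerate.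

**Step 8**
Reactants: 11 (1S,2R)-2,6-bis(3,4-dimethoxyphenyl)-3,7-dioxabicyclo[3.3.0]oct-5-en-1-ol
Product: 12 (+)-gmelinol, (1S,2R,5R,6R)-2,6-bis(3,4-dimethoxyphenyl)-3,7-dioxabicyclo[3.3.0]octan-1-ol
Conditions: H2 (1 atm), 5% Rh on Al2O3, Et3N (trace), EtOAc, rt
Reagents that add atoms: none
Why: Heterogeneous syn-hydrogenation of the tetrasubstituted enol ether should occur from the face that carries the C1 hydroxyl (the other face is closed by C2 and would give a trans-fused bicycle), so H-5 comes cis to the hydroxyl and H-6 cis to H-5, which places the C6 aryl endo; Rh on Al2O3 with a trace of amine is chosen to avoid hydrogenolysis of the benzylic C–O bonds and acid-induced loss of the tertiary allylic alcohol.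

**Compound list**

1 | 4-iodo-1,2-dimethoxybenzene | COc1ccc(I)cc1OC | starting material
2 | prop-2-yn-1-ol | C#CCO | starting material
3 | 3-(3,4-dimethoxyphenyl)prop-2-yn-1-ol | COc1ccc(C#CCO)cc1OC | intermediate
4 | (2E)-3-(3,4-dimethoxyphenyl)prop-2-en-1-ol | COc1ccc(/C=C/CO)cc1OC | starting material
5 | tert-butyl (2E)-3-(3,4-dimethoxyphenyl)prop-2-en-1-yl carbonate | CC(C)(C)OC(=O)OC/C=C/c1ccc(OC)c(OC)c1 | intermediate
6 | 4-[(1S)-1-{[3-(3,4-dimethoxyphenyl)prop-2-yn-1-yl]oxy}prop-2-en-1-yl]-1,2-dimethoxybenzene | COc1ccc(cc1OC)[C@@H](OCC#Cc1ccc(OC)c(OC)c1)C=C | intermediate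
7 | (3R)-3-(3,4-dimethoxyphenyl)-3-{[3-(3,4-dimethoxyphenyl)prop-2-yn-1-yl]oxy}propane-1,2-diol (both C2 epimers) | COc1ccc(cc1OC)[C@@H](OCC#Cc1ccc(OC)c(OC)c1)C(O)CO | intermediate
8 | (1R)-1-(3,4-dimethoxyphenyl)-1-{[3-(3,4-dimethoxyphenyl)prop-2-yn-1-yl]oxy}-3-[(triethylsilyl)oxy]propan-2-ol (both C2 epimers) | COc1ccc(cc1OC)[C@@H](OCC#Cc1ccc(OC)c(OC)c1)C(O)CO[Si](CC)(CC)CC | intermediate
9 | (1R)-1-(3,4-dimethoxyphenyl)-1-{[3-(3,4-dimethoxyphenyl)prop-2-yn-1-yl]oxy}-3-[(triethylsilyl)oxy]propan-2-one | COc1ccc(cc1OC)[C@@H](OCC#Cc1ccc(OC)c(OC)c1)C(=O)CO[Si](CC)(CC)CC | intermediate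
10 | triethyl{[(1S,2R)-2,6-bis(3,4-dimethoxyphenyl)-3,7-dioxabicyclo[3.3.0]oct-5-en-1-yl]oxy}silane | COc1ccc([C@H]2OCC3=C(c4ccc(OC)c(OC)c4)OC[C@]23O[Si](CC)(CC)CC)cc1OC | intermediate
11 | (1S,2R)-2,6-bis(3,4-dimethoxyphenyl)-3,7-dioxabicyclo[3.3.0]oct-5-en-1-ol | COc1ccc([C@H]2OCC3=C(c4ccc(OC)c(OC)c4)OC[C@]23O)cc1OC | intermediate
12 | (+)-gmelinol, (1S,2R,5R,6R)-2,6-bis(3,4-dimethoxyphenyl)-3,7-dioxabicyclo[3.3.0]octan-1-ol | COc1ccc([C@H]2OC[C@@H]3[C@H](c4ccc(OC)c(OC)c4)OC[C@]23O)cc1OC | target

**Step count**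

Total steps: 8. Longest linear sequence: 7 steps (steps 2 to 8 from compound 4, or steps 1 and 3 to 8 from compound 1).

**Steps most likely to fail**

Step 7 (proposed new method). The silylated, doubly oxygen-flanked ketone may not be electrophilic enough for the alkyne. The aryl-propargyl ether may ionise under the Lewis acid. The vinyl cation may be diverted to the carbonyl oxygen (metathesis) or to the C2 aryl ring. The facial control at C1 may be poor. The fallback uses known chemistry, sets out from 9 and returns at 12.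
- Palladium-catalysed syn-hydrostannation of 9 (PdCl2(PPh3)2, Bu3SnH, THF) should put tin on the alkyne carbon next to the CH2O group and give the vinylstannane (1R)-1-(3,4-dimethoxyphenyl)-1-{[(2E)-3-(3,4-dimethoxyphenyl)-2-(tributylstannyl)prop-2-en-1-yl]oxy}-3-[(triethylsilyl)oxy]propan-2-one F1.
- Iododestannylation (I2, CH2Cl2, 0 °C) should give the vinyl iodide (1R)-1-(3,4-dimethoxyphenyl)-1-{[(2E)-3-(3,4-dimethoxyphenyl)-2-iodoprop-2-en-1-yl]oxy}-3-[(triethylsilyl)oxy]propan-2-one F2.
- An intramolecular Nozaki–Hiyama–Kishi reaction (CrCl2, NiCl2 cat., DMF) should form the C1–C5 bond with the same aryl-anti preference and give (2R,3S,4E)-2-(3,4-dimethoxyphenyl)-4-[(3,4-dimethoxyphenyl)methylidene]-3-{[(triethylsilyl)oxy]methyl}oxolan-3-ol F3.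
- Hydroboration–oxidation (BH3·SMe2, then NaOH/H2O2) should give the benzylic alcohol (2R,3S)-2-(3,4-dimethoxyphenyl)-4-[(3,4-dimethoxyphenyl)(hydroxy)methyl]-3-{[(triethylsilyl)oxy]methyl}oxolan-3-ol F4.
- Dess–Martin oxidation should give the aryl ketone (3,4-dimethoxyphenyl)[(4S,5R)-5-(3,4-dimethoxyphenyl)-4-hydroxy-4-{[(triethylsilyl)oxy]methyl}oxolan-3-yl]methanone F5.
- Bu4NF should remove the silyl group, and the primary hydroxyl should close on the ketone to the cis-fused hemiketal (1S,2R,5S)-2,6-bis(3,4-dimethoxyphenyl)-3,7-dioxabicyclo[3.3.0]octane-1,6-diol F6, C5 equilibrating through the enol.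
- Et3SiH/BF3·OEt2 at −78 °C should reduce the cyclic oxocarbenium ion from the convex face and give 12 with the C6 aryl endo.

Step 8. Hydrogenolysis of a benzylic C–O bond, partial saturation of an arene ring, stalling of the tetrasubstituted enol ether on the metal surface, or aromatisation of the hydroxy enol ether to a furan may occur. The fallback sets out from 11 and returns at 12 with no new compound. It replaces surface hydrogenation by stepwise hydrogen-atom-transfer hydrogenation (Mn(dpm)3 cat., PhSiH3, t-BuOOH, i-PrOH, rt). A hydrogen atom should add to C5 to give the cis-fused α-oxy benzylic radical at C6, which should take its hydrogen from the convex face.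

Step 3. The functionalised copper alkoxide may give poor branched-to-linear selectivity or eroded enantioselectivity, and the alkyne may inhibit the iridium catalyst. The fallback sets out from 3 and returns at 6.
- Appel bromination of 3 (CBr4, PPh3, CH2Cl2) should give 4-(3-bromoprop-1-yn-1-yl)-1,2-dimethoxybenzene F7.
- Catalytic asymmetric vinylation of 3,4-dimethoxybenzaldehyde (divinylzinc, 3-exo-morpholinoisoborneol of the appropriate antipode) should give (1S)-1-(3,4-dimethoxyphenyl)prop-2-en-1-ol F8.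
- Williamson etherification of F8 with F7 (NaH, THF/DMF, 0 °C) should give 6 with the stereocentre untouched.

**Further compounds**

F1 | step 7 | (1R)-1-(3,4-dimethoxyphenyl)-1-{[(2E)-3-(3,4-dimethoxyphenyl)-2-(tributylstannyl)prop-2-en-1-yl]oxy}-3-[(triethylsilyl)oxy]propan-2-one | COc1ccc(/C=C(/[Sn](CCCC)(CCCC)CCCC)CO[C@H](c2ccc(OC)c(OC)c2)C(=O)CO[Si](CC)(CC)CC)cc1OC
F2 | step 7 | (1R)-1-(3,4-dimethoxyphenyl)-1-{[(2E)-3-(3,4-dimethoxyphenyl)-2-iodoprop-2-en-1-yl]oxy}-3-[(triethylsilyl)oxy]propan-2-one | COc1ccc(/C=C(/I)CO[C@H](c2ccc(OC)c(OC)c2)C(=O)CO[Si](CC)(CC)CC)cc1OC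
F3 | step 7 | (2R,3S,4E)-2-(3,4-dimethoxyphenyl)-4-[(3,4-dimethoxyphenyl)methylidene]-3-{[(triethylsilyl)oxy]methyl}oxolan-3-ol | COc1ccc([C@H]2OC/C(=C\c3ccc(OC)c(OC)c3)[C@]2(O)CO[Si](CC)(CC)CC)cc1OC
F4 | step 7 | (2R,3S)-2-(3,4-dimethoxyphenyl)-4-[(3,4-dimethoxyphenyl)(hydroxy)methyl]-3-{[(triethylsilyl)oxy]methyl}oxolan-3-ol | COc1ccc([C@H]2OCC(C(O)c3ccc(OC)c(OC)c3)[C@]2(O)CO[Si](CC)(CC)CC)cc1OC
F5 | step 7 | (3,4-dimethoxyphenyl)[(4S,5R)-5-(3,4-dimethoxyphenyl)-4-hydroxy-4-{[(triethylsilyl)oxy]methyl}oxolan-3-yl]methanone | COc1ccc([C@H]2OCC(C(=O)c3ccc(OC)c(OC)c3)[C@]2(O)CO[Si](CC)(CC)CC)cc1OC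
F6 | step 7 | (1S,2R,5S)-2,6-bis(3,4-dimethoxyphenyl)-3,7-dioxabicyclo[3.3.0]octane-1,6-diol | COc1ccc([C@H]2OC[C@@H]3C(O)(c4ccc(OC)c(OC)c4)OC[C@]23O)cc1OC
F0 | step 8 | none | none
F7 | step 3 | 4-(3-bromoprop-1-yn-1-yl)-1,2-dimethoxybenzene | COc1ccc(C#CCBr)cc1OC
F8 | step 3 | (1S)-1-(3,4-dimethoxyphenyl)prop-2-en-1-ol | COc1ccc(cc1OC)[C@@H](O)C=C
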